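Friday's flask ends with more target than Thursday's, 71.3% against 58.1%, though it ran hotter. Thursday's flask is the one asked about.

all flasks: substrate 12 mM; free enzyme 0.0025 mol%

| flask | temperature | remark | time |
|---|---|---|---|
| Thursday's | 37 °C | the very flask that is asked about, followed so far |  |
| Friday's | 43 °C | run made earlier |  |
| flask | 37 °C |  | 6.0 d |

- cedar: at 6.0 d raise the temperature by 15 K, then wait 12 d
- ash: change nothing and wait 12 d more
- birch: at 6.0 d add free enzyme, 100% of the amount charged, then wait 12 d
- elm: at 6.0 d take out 90% of the target then present, then wait 12 d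

- percent here means substrate units held: one homo dimer counts as two
- target that was removed still counts
- candidate steps: free enzyme -> unfolded enzyme; substrate + free enzyme -> target + free enzyme; free enzyme -> spent catalyst; 2 substrate -> homo dimer; target + free enzyme <-> isomer of the product + free enzyme
- additions bring no volume worth counting

1. target, in percent of the substrate first charged, at 6.0 d
2. what to do for the largest gain in target; "none" if nothing gains more than 2 percentage points (cedar / ash / birch / elm / none)
3. target present, with what was taken out counted in, in percent of the substrate first charged, after ash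
4. target present, with what was taken out counted in, in percent of the substrate first charged, after birch

| run | time / h | target / % | substrate / % |
|---|---|---|---|
| Thursday's | 20.0 | 71.6 | 0 |
| Thursday's | 40.0 | 62.5 | 0.4 |
| Thursday's | 60.0 | 60.2 | 0 |
| Thursday's | 72.0 | 58.5 | 0 |
| Thursday's | 96.0 | 58.1 | 0 |
| Thursday's | 120 | 58.1 | 0 |
| Thursday's | 144 | 58.1 | 0.5 |
| Friday's | 20.0 | 74.3 | 0.6 |
| Friday's | 40.0 | 71.0 | 0 |
| Friday's | 60.0 | 72.4 | 0 |
| Friday's | 72.0 | 70.9 | 0.3 |
| Friday's | 96.0 | 71.3 | 0 |
| Friday's | 120 | 71.1 | 0 |
| Friday's | 144 | 71.3 | 0 |

(readings scatter by 0.5 percentage points)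

Down the substrate column, Thursday's flask reads 0% at 20.0 h, so the later target readings follow the passing of target into the isomer of the product. Down its target column the falls shrink: 9.1 percentage points between the first two rows, then 2.3 points. From 96.0 h to 144 h the rows read alike at 58.1%. Friday's column stops sooner, near 40.0 h, and higher. Friday's flask, warmer and otherwise charged alike, stopping earlier at more target reads as enzyme dying sooner: kinetic control, not a balance.

Taking the whole charge as passing first into target, the last reading of Thursday's flask says that one charge of enzyme at 37 °C leaves 58.1% of that target. Call this s, the survival share of one charge. At 37 °C, and while the way back from the isomer of the product stays small, this reckoning takes enzyme to remove a fixed part of whatever target stands, so charges multiply: a second charge leaves s of what the first left, and a part x of a charge leaves s to the power x.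

This reckoning puts target at s for now and after ash. Thursday's target column reads flat from 96.0 h to 144 h, so this reckoning expects no gain of 2 points from cedar or elm either. Birch sends the first answer round again: s times s gives 33.8%, a loss, so the choice is none.

The forecast gives 58.1%, none, 58.1% after ash and 43% after birch, where “fresh enzyme only drains target further”; this reckoning stands lower on birch.

The flask gives 57.6% at 6.0 d, 57.5% after ash and 33.7% after birch, and the choice is none.

    free enzyme → unfolded enzyme (k = 4.24 × 10⁻⁷ s⁻¹, Ea = 181 kJ mol⁻¹)
    substrate + free enzyme → target + free enzyme, rate k2*[substrate]*[free enzyme]/(1 + ([substrate]/Km2)) (18.5 mM, k = 3800 L mol⁻¹ s⁻¹, Ea = 26.0 kJ mol⁻¹)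
    free enzyme → spent catalyst (k = 1.26 × 10⁻⁵ s⁻¹, Ea = 103 kJ mol⁻¹)
    2 substrate → homo dimer (k = 2.77 × 10⁻⁴ L mol⁻¹ s⁻¹, Ea = 65.0 kJ mol⁻¹)
    target + free enzyme ⇌ isomer of the product + free enzyme, rate k5*[free enzyme]*[target] forward; the back reaction follows from the equilibrium constant (K = 26.0, k = 24.5 L mol⁻¹ s⁻¹, Ea = 41.0 kJ mol⁻¹, ΔH = −71.0 kJ mol⁻¹)
    (constants at 37 °C)

At 144 h Thursday's flask holds 0.117% of its catalyst as free enzyme, 3.25% as unfolded enzyme and 96.6% as spent catalyst. One reason for the stop is that loss: the same run with the step to spent catalyst struck out holds 6.46% target at 6.0 d, not 57.6%.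

A flask like Thursday's with 0.001 mol% of free enzyme has 0.400 of Thursday's charge, so s to that power gives 80.5% target. The simulated flask holds 79.7%.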